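**Retrosynthetic overview**

1. Didemnimide D (11) has no stereocentre. The feature used is its maleimide ring: the C3=C4 double bond carries the 6-bromoindol-3-yl and 1-methylimidazol-5-yl groups and is flanked by the C2 and C5 carbonyls, both bonded to the single imide nitrogen N1.
2. Cutting C2–C3, C4–C5, N1–C2 and N1–C5 together leads to a diheteroarylalkyne (6), two molecules of CO (7) and a removable primary amine (8). Because the two carbonyls are made equivalent by N1, either orientation of addition to the unsymmetrical alkyne gives the same imide (9).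
3. Alkyne 6 comes from an iodide-selective Sonogashira coupling of N-Boc-6-bromo-3-iodoindole (4) with 5-ethynyl-1-methylimidazole (5); 4 comes from 6-bromoindole (1) by C3 iodination and N-Boc protection.
4. Ring order: the indole and imidazole rings are bought, the maleimide is the only ring built (step 4), and one acid treatment then removes the N-Boc and N-(2,4-dimethoxybenzyl) groups.

Key step: step 4

Remark on the chemistry: O2 with catalytic Cu(OAc)2 is taken as terminal oxidant in step 4, because a quinone oxidant would be consumed by conjugate addition of the primary amine. Loss of the indole N-Boc group to the amine during step 4 would be harmless, since the N–H compound 10 is the next intermediate in any case.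

**Route**

Step 1
Reactants: 1 6-bromo-1H-indole
Product: 2 6-bromo-3-iodo-1H-indole (light-sensitive; isolated by aqueous NaHSO3 work-up and used at once)
Conditions: I2, KOH, DMF, rt
Reagents that add atoms: iodine, II
Why: Electrophilic aromatic substitution by iodine under base takes place at C3, the most nucleophilic indole position, and leaves the benzenoid ring and its bromide untouched.

Step 2
Reactants: 2 6-bromo-3-iodo-1H-indole; 3 di-tert-butyl dicarbonate
Product: 4 tert-butyl 6-bromo-3-iodo-1H-indole-1-carboxylate
Conditions: Boc2O, 4-(dimethylamino)pyridine (cat.), CH2Cl2, rt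
Reagents that add atoms: di-tert-butyl dicarbonate (3), CC(C)(C)OC(=O)OC(=O)OC(C)(C)C
Why: Nucleophile-catalysed N-acylation of the indole nitrogen (carbamate protection) stabilises the sensitive 3-iodoindole and later tempers the electron-rich alkyne.

Step 3
Reactants: 4 tert-butyl 6-bromo-3-iodo-1H-indole-1-carboxylate; 5 5-ethynyl-1-methyl-1H-imidazole
Product: 6 tert-butyl 6-bromo-3-[(1-methyl-1H-imidazol-5-yl)ethynyl]-1H-indole-1-carboxylate
Conditions: PdCl2(PPh3)2 (3 mol%), CuI (5 mol%), Et3N, THF, degassed, rt
Reagents that add atoms: 5-ethynyl-1-methyl-1H-imidazole (5), C#Cc1cncn1C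
Why: In this Sonogashira coupling zerovalent palladium inserts into the C3–I bond far faster than into the C6–Br bond at room temperature, so the copper acetylide of 5 should couple at C3 only.

Step 4
Reactants: 6 tert-butyl 6-bromo-3-[(1-methyl-1H-imidazol-5-yl)ethynyl]-1H-indole-1-carboxylate; 7 carbon monoxide; 8 2,4-dimethoxybenzylamine
Product: 9 tert-butyl 6-bromo-3-[1-(2,4-dimethoxybenzyl)-4-(1-methyl-1H-imidazol-5-yl)-2,5-dioxo-2,5-dihydro-1H-pyrrol-3-yl]-1H-indole-1-carboxylate
Conditions: PdCl2(MeCN)2 (10 mol%), Cu(OAc)2 (20 mol%), CO/O2 (4:1, 1 atm), MeCN, 60 °C; 8 (2 equiv) added slowly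
Reagents that add atoms: carbon monoxide (7), [C-]#[O+]; 2,4-dimethoxybenzylamine (8), COc1ccc(CN)c(OC)c1
Why: This is the palladium-catalysed oxidative double aminocarbonylation of an internal alkyne, known for diarylalkynes with primary amines and CO as a route to 3,4-diarylmaleimides: amine 8 and CO form a carbamoylpalladium species on divalent palladium, the alkyne of 6 inserts syn into its Pd–C bond to give a (Z)-β-carbamoylvinylpalladium intermediate, and a second CO inserts to an acylpalladium held cis to the secondary amide. The amide nitrogen then attacks the acyl carbon in a 5-exo-trig acyl substitution (equivalent to C–N reductive elimination from a six-membered palladacycle), which closes the maleimide ring and releases zerovalent palladium that Cu(OAc)2 and O2 return to the divalent state. No stereocentre is formed, and the cis arrangement of the two carbonyls that ring closure requires follows from the syn insertion. Since both carbonyls end on the same nitrogen, the two insertion orientations on the unsymmetrical alkyne converge on 9 and no regiocontrol is needed. The selectivity that is needed is chemoselectivity for the alkyne over the C6–Br bond and over urea formation: phosphine-free palladium under CO adds only sluggishly to an electron-rich aryl bromide at 60 °C and is reoxidised quickly, while slow addition of 8 keeps the carbamoylpalladium species reacting with the alkyne instead of a second amine. The N-Boc group damps the ynamine-like character of the 3-alkynylindole against hydroamination, and the imidazole N3, which cannot chelate across the alkyne, should only slow the catalyst as a ligand, which the 10 mol% loading allows for.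

Step 5
Reactants: 9 tert-butyl 6-bromo-3-[1-(2,4-dimethoxybenzyl)-4-(1-methyl-1H-imidazol-5-yl)-2,5-dioxo-2,5-dihydro-1H-pyrrol-3-yl]-1H-indole-1-carboxylate
Product: 11 didemnimide D [3-(6-bromo-1H-indol-3-yl)-4-(1-methyl-1H-imidazol-5-yl)-1H-pyrrole-2,5-dione], via N-(2,4-dimethoxybenzyl)didemnimide D 10 (not isolated)
Conditions: TFA, anisole, CH2Cl2, rt; then TFA/anisole, 70 °C; aq NaHCO3 work-up
Reagents that add atoms: none
Why: In this acidolysis the tert-butyl carbamate fragments to isobutene and CO2 at room temperature, and on heating the O-protonated imide ionises to the 2,4-dimethoxybenzyl cation, which anisole traps by Friedel–Crafts alkylation, while the aryl bromide, imidazole and maleimide are stable to TFA.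

**Compound list**

1 | 6-bromo-1H-indole | Brc1ccc2cc[nH]c2c1 | starting material
2 | 6-bromo-3-iodo-1H-indole | Brc1ccc2c(I)c[nH]c2c1 | intermediate
3 | di-tert-butyl dicarbonate | CC(C)(C)OC(=O)OC(=O)OC(C)(C)C | starting material
4 | tert-butyl 6-bromo-3-iodo-1H-indole-1-carboxylate | CC(C)(C)OC(=O)n1cc(I)c2ccc(Br)cc21 | intermediate
5 | 5-ethynyl-1-methyl-1H-imidazole | C#Cc1cncn1C | starting material
6 | tert-butyl 6-bromo-3-[(1-methyl-1H-imidazol-5-yl)ethynyl]-1H-indole-1-carboxylate | Cn1cncc1C#Cc1cn(C(=O)OC(C)(C)C)c2cc(Br)ccc12 | intermediate
7 | carbon monoxide | [C-]#[O+] | starting material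
8 | 2,4-dimethoxybenzylamine | COc1ccc(CN)c(OC)c1 | starting material
9 | tert-butyl 6-bromo-3-[1-(2,4-dimethoxybenzyl)-4-(1-methyl-1H-imidazol-5-yl)-2,5-dioxo-2,5-dihydro-1H-pyrrol-3-yl]-1H-indole-1-carboxylate | CC(C)(C)OC(=O)n1cc(C2=C(c3cncn3C)C(=O)N(Cc3ccc(OC)cc3OC)C2=O)c2ccc(Br)cc21 | intermediate
10 | 3-(6-bromo-1H-indol-3-yl)-1-(2,4-dimethoxybenzyl)-4-(1-methyl-1H-imidazol-5-yl)-1H-pyrrole-2,5-dione | COc1ccc(CN2C(=O)C(c3c[nH]c4cc(Br)ccc34)=C(c3cncn3C)C2=O)c(OC)c1 | intermediate (not isolated)
11 | didemnimide D, 3-(6-bromo-1H-indol-3-yl)-4-(1-methyl-1H-imidazol-5-yl)-1H-pyrrole-2,5-dione | Cn1cncc1C1=C(c2c[nH]c3cc(Br)ccc23)C(=O)NC1=O | target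

**Totals**

Total step count: 5. Longest linear sequence: 5 steps (1 → 2 → 4 → 6 → 9 → 11).

**Steps most likely to fail**

Step 4 (key step). The imidazole nitrogen may bind divalent palladium so firmly that turnover stalls. The amine may also be diverted into urea by carbonylation with a second amine, or the alkyne may be hydroaminated before it inserts. The fallback uses known chemistry, sets out from 1 and returns at 11: the maleimide is built by base-mediated condensation of an arylglyoxylate with an arylacetamide. 6-Bromoindole 1 is acylated at C3 with oxalyl chloride in Et2O at 0 °C to 2-(6-bromo-1H-indol-3-yl)-2-oxoacetyl chloride F1, which is quenched with methanol to methyl 2-(6-bromo-1H-indol-3-yl)-2-oxoacetate F2. Purchased 2-(1-methyl-1H-imidazol-5-yl)acetic acid hydrochloride is esterified (SOCl2, MeOH) to methyl 2-(1-methyl-1H-imidazol-5-yl)acetate F3, and NH3 in MeOH converts this into 2-(1-methyl-1H-imidazol-5-yl)acetamide F4. F2 and F4 with KOtBu in THF (0 °C to rt), followed by an HCl quench to complete the dehydration, should give 11 directly, so that steps 2, 3 and 5 fall away.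

Step 5. Ionisation of the N-benzylic bond may be slow because the imide nitrogen is a poor donor, and the benzylic cation may re-alkylate the indole instead of anisole. The fallback sets out from 9 and returns at 11. Saponification of 9 with KOH in EtOH/H2O at reflux opens the imide and removes the carbamate. Acidification with HCl then recloses the diacid to the anhydride 3-(6-bromo-1H-indol-3-yl)-4-(1-methyl-1H-imidazol-5-yl)furan-2,5-dione F5. Heating F5 with NH4OAc (melt, 140 °C) should convert it into imide 11.

Step 3. Oxidative dimerisation of the ethynylimidazole (Glaser coupling), or binding of copper and palladium by its basic nitrogen, may outpace the cross-coupling; forcing the reaction by heating would start to engage the C6 bromide. The fallback sets out from 4 and returns at 6, with the roles of the partners exchanged. Compound 4 is coupled with ethynyltrimethylsilane (PdCl2(PPh3)2, CuI, Et3N, THF, rt) to tert-butyl 6-bromo-3-[(trimethylsilyl)ethynyl]-1H-indole-1-carboxylate F6. Bu4NF buffered with AcOH in THF at 0 °C then gives tert-butyl 6-bromo-3-ethynyl-1H-indole-1-carboxylate F7. A second Sonogashira coupling of F7 with purchased 5-iodo-1-methyl-1H-imidazole (PdCl2(PPh3)2, CuI, Et3N, DMF, 40 °C) should give 6.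

**Further compounds**

F1 | step 4 | 2-(6-bromo-1H-indol-3-yl)-2-oxoacetyl chloride | O=C(Cl)C(=O)c1c[nH]c2cc(Br)ccc12
F2 | step 4 | methyl 2-(6-bromo-1H-indol-3-yl)-2-oxoacetate | COC(=O)C(=O)c1c[nH]c2cc(Br)ccc12
F3 | step 4 | methyl 2-(1-methyl-1H-imidazol-5-yl)acetate | COC(=O)Cc1cncn1C
F4 | step 4 | 2-(1-methyl-1H-imidazol-5-yl)acetamide | NC(=O)Cc1cncn1C
F5 | step 5 | 3-(6-bromo-1H-indol-3-yl)-4-(1-methyl-1H-imidazol-5-yl)furan-2,5-dione | Cn1cncc1C1=C(c2c[nH]c3cc(Br)ccc23)C(=O)OC1=O
F6 | step 3 | tert-butyl 6-bromo-3-[(trimethylsilyl)ethynyl]-1H-indole-1-carboxylate | CC(C)(C)OC(=O)n1cc(C#C[Si](C)(C)C)c2ccc(Br)cc21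
F7 | step 3 | tert-butyl 6-bromo-3-ethynyl-1H-indole-1-carboxylate | CC(C)(C)OC(=O)n1cc(C#C)c2ccc(Br)cc21
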